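**Retrosynthetic overview**
1. The ten-membered carbocycle is closed last, at C1–C10, by a new carbene-catalysed hydroacylation of an isopropenyl-type enol acetate by the C1 aldehyde; this sets C10 and delivers the tertiary acetate. The C13 acetate is exchanged for a PMB ether until the end.
2. The enol acetate comes from a terminal alkyne (AcOH addition); C8 comes from asymmetric propargylation of a 7-formyl butenolide; the C1 aldehyde comes from cleavage of the prenyl alkene of nerol.
3. The butenolide (second ring) comes from iodolactonisation of a 2,3-allenoic acid made by Pd-catalysed hydroxycarbonylation of a propargylic mesylate (C6 by centre-to-axis-to-centre chirality transfer); the vinyl iodide is then formylated.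
4. The C6 carbinol comes from Noyori reduction of an epoxy ynone (PMB propargyl ether plus epoxy aldehyde); the oxirane (first ring; C4, C5) comes from Sharpless epoxidation of nerol.
5. Ring order: oxirane, then butenolide, then ten-membered carbocycle.

Assumption: germacrane numbering (C1–C15; lactone C12, acetoxymethyl C13) is used for skeleton positions, and PMB propargyl ether and allenylboronic acid pinacol ester are bought.

Target configuration from the SMILES: 4R, 5S, 6S, 8S, 10R, with C3 and C6 cis on the oxirane (a nerol-type, Z-derived epoxide).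

**Step 1**
Reactants: 1 nerol
Product: 2 (2S,3R)-2,3-epoxynerol
Conditions: Ti(OiPr)4 (10 mol %), L-(+)-diethyl tartrate (12 mol %), t-BuOOH, 4 Å MS, CH2Cl2, −20 °C
Reagents that add atoms: tert-butyl hydroperoxide, CC(C)(C)OO
Why: Sharpless asymmetric epoxidation; the L-(+)-tartrate complex epoxidises only the allylic alcohol alkene and gives the (2S,3R)-oxirane, which fixes C4 (R) and C5 (S).

**Step 2**
Reactants: 2 (2S,3R)-2,3-epoxynerol
Product: 3 (2R,3R)-epoxy aldehyde
Conditions: TEMPO (10 mol %), PhI(OAc)2, CH2Cl2, rt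
Reagents that add atoms: none
Why: Oxoammonium (TEMPO) oxidation of the primary alcohol stops at the aldehyde and does not touch the oxirane stereocentres or the alkene.

**Step 3**
Reactants: 3 (2R,3R)-epoxy aldehyde; 4 PMB propargyl ether
Product: 7 propargylic alcohols (C6 epimer mixture), via lithium acetylide 5 (not isolated), via lithium alkoxide 6 (not isolated)
Conditions: 4, n-BuLi, THF, −78 °C; add 3; H2O quench
Reagents that add atoms: none
Why: Acetylide 1,2-addition to the aldehyde forms C6–C7; the C6 configuration is irrelevant because it is erased in step 4.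

**Step 4**
Reactants: 7 propargylic alcohols (C6 epimer mixture)
Product: 8 epoxy ynone
Conditions: Dess–Martin periodinane, pyridine, CH2Cl2, 0 °C
Reagents that add atoms: none
Why: Dess–Martin oxidation converts both epimers into one ynone under buffered, non-epimerising conditions.

**Step 5**
Reactants: 8 epoxy ynone
Product: 9 (1R)-propargylic alcohol
Conditions: Ru[(S,S)-TsDPEN](p-cymene) (2 mol %; TsDPEN = N-tosyl-1,2-diphenylethylenediamine), i-PrOH, rt
Reagents that add atoms: none
Why: Noyori asymmetric transfer hydrogenation; the (S,S) catalyst places the alkyne in the aryl position of the model and delivers hydride under catalyst control to give the 1R carbinol, and material from the minor epoxide enantiomer becomes a separable diastereomer.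

**Step 6**
Reactants: 9 (1R)-propargylic alcohol
Product: 10 (1R)-propargylic mesylate
Conditions: MsCl, Et3N, CH2Cl2, −40 °C; used crude
Reagents that add atoms: methanesulfonyl chloride, CS(=O)(=O)Cl
Why: O-Sulfonylation with retention gives the leaving group needed for the SN2' carbonylation.

**Step 7**
Reactants: 10 (1R)-propargylic mesylate
Product: 11 (Ra)-allenoic acid
Conditions: Pd(PPh3)4 (5 mol %), CO (1 atm), 2,6-lutidine, THF/H2O, 0 °C to rt; pH 4 work-up
Reagents that add atoms: carbon monoxide, [C-]#[O+]; water, O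
Why: Palladium-catalysed hydroxycarbonylation of a propargylic mesylate; zerovalent palladium attacks C11 anti to the mesylate (SN2'), CO inserts with retention, and the C6 centre is thereby transferred to the (Ra) allene axis.

**Step 8**
Reactants: 11 (Ra)-allenoic acid
Product: 12 4-iodobutenolide
Conditions: N-iodosuccinimide, CH2Cl2, 0 °C, dark
Reagents that add atoms: N-iodosuccinimide, O=C1CCC(=O)N1I
Why: Iodolactonisation of a 2,3-allenoic acid; the carboxyl oxygen can reach C6 only from its own side of the axis while iodine adds to C7, so the (Ra) axis gives the C6 configuration of the target (net inversion relative to 9).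

**Step 9**
Reactants: 12 4-iodobutenolide
Product: 13 4-formylbutenolide
Conditions: Pd(PPh3)4 (5 mol %), CO (3 atm), Bu3SnH (syringe pump), toluene, 50 °C
Reagents that add atoms: carbon monoxide, [C-]#[O+]
Why: Palladium-catalysed reductive carbonylation (formylation) of the activated vinyl iodide installs C8 as an aldehyde; slow hydride addition suppresses simple reduction.

**Step 10**
Reactants: 13 4-formylbutenolide; 14 allenylboronic acid pinacol ester
Product: 16 (8S)-homopropargylic alcohol, via pinacol borate ester 15 (not isolated)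
Conditions: 14 (1.5 equiv), (S)-3,3'-bis(2,4,6-triisopropylphenyl)-1,1'-binaphthyl-2,2'-diyl hydrogen phosphate (10 mol %), 4 Å MS, toluene, −20 °C; aqueous work-up
Reagents that add atoms: none
Why: Chiral phosphoric acid-catalysed asymmetric propargylation; SE2' transfer through a closed chair transition state to the Si face of the aldehyde forms C8–C9 and sets C8 (S) under catalyst control.

**Step 11**
Reactants: 16 (8S)-homopropargylic alcohol
Product: 17 C8 propanoate
Conditions: (EtCO)2O, pyridine, DMAP (cat.), CH2Cl2, 0 °C to rt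
Reagents that add atoms: propanoic anhydride, CCC(=O)OC(=O)CC
Why: DMAP-catalysed acylation installs the final C8 ester with retention; no β-elimination is possible because C10 is still an alkyne carbon.

**Step 12**
Reactants: 17 C8 propanoate
Product: 19 C1 aldehyde, via vicinal diol 18 (not isolated)
Conditions: OsO4 (2 mol %), NMO, acetone/H2O, rt; then NaIO4, THF/H2O
Reagents that add atoms: N-methylmorpholine N-oxide, C[N+]1([O-])CCOCC1; osmium tetroxide (catalytic oxygen carrier), O=[Os](=O)(=O)=O
Why: Upjohn dihydroxylation followed by periodate cleavage; only the electron-rich trisubstituted prenyl alkene reacts, while the electron-poor tetrasubstituted butenolide alkene and the alkyne are left.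

**Step 13**
Reactants: 19 C1 aldehyde
Product: 20 enol acetate aldehyde
Conditions: [RuCl2(p-cymene)]2 (1 mol %), P(2-furyl)3 (2 mol %), Na2CO3 (4 mol %), AcOH (1.5 equiv), toluene, 50 °C
Reagents that add atoms: acetic acid, CC(O)=O
Why: Ruthenium-catalysed Markovnikov hydro-acyloxylation of the terminal alkyne gives the 2-acetoxy-1-alkene (C10 carries OAc, C14 is CH2) under buffered conditions.

**Step 14**
Reactants: 20 enol acetate aldehyde
Product: 21 macrocyclic PMB ether
Conditions: cis-2-mesityl-5a,10b-dihydro-4H,6H-indeno[2,1-b][1,2,4]triazolo[4,3-d][1,4]oxazin-2-ium chloride (20 mol %; enantiomer chosen for the C10 configuration of 21), i-Pr2NEt (20 mol %), 1,4-dioxane, 60 °C, syringe-pump addition to 0.002 M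
Reagents that add atoms: none
Why: Proposed new method: the triazolylidene adds to the C1 aldehyde to give the Breslow enaminol, which in one concerted, asynchronous ene-type step passes its O–H proton to the terminal CH2 (C14) of the enol acetate while its nucleophilic carbon bonds to C10. The acetoxy group polarises the alkene in exactly this Markovnikov sense, the step consumes the C=C and is irreversible, so the reversible aldehyde self-benzoin is funnelled to the ring under high dilution. The chiral carbene is chosen to direct attack to the Si face of C10, giving 10R with the acetate already in place; the sense of induction is not established for this substrate. Closest known reaction: NHC-catalysed intramolecular hydroacylation of unactivated alkenes giving five- and six-membered ketones with quaternary centres; it has not been demonstrated with an enol ester acceptor or for a ten-membered ring.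

**Step 15**
Reactants: 21 macrocyclic PMB ether
Product: 22 C13 alcohol
Conditions: DDQ, CH2Cl2/pH 7 buffer (10:1), 0 °C to rt
Reagents that add atoms: none
Why: Oxidative cleavage of the PMB ether by DDQ is neutral and leaves the esters, the oxirane and the base-sensitive C6–H untouched.

**Step 16**
Reactants: 22 C13 alcohol
Product: 23 target CNP0285168.2
Conditions: Ac2O, pyridine, DMAP (cat.), CH2Cl2, 0 °C
Reagents that add atoms: acetic anhydride, CC(=O)OC(C)=O
Why: DMAP-catalysed acetylation of the only free (primary) hydroxyl completes the target without epimerisation.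

**Compound list**
1 | nerol, (2Z)-3,7-dimethylocta-2,6-dien-1-ol | CC(C)=CCC/C(C)=C\CO | starting material
2 | [(2S,3R)-3-methyl-3-(4-methylpent-3-en-1-yl)oxiran-2-yl]methanol | CC(C)=CCC[C@@]1(C)O[C@H]1CO | intermediate
3 | (2R,3R)-3-methyl-3-(4-methylpent-3-en-1-yl)oxirane-2-carbaldehyde | CC(C)=CCC[C@@]1(C)O[C@H]1C=O | intermediate
4 | 1-methoxy-4-[(prop-2-yn-1-yloxy)methyl]benzene (PMB propargyl ether) | C#CCOCc1ccc(OC)cc1 | starting material
5 | lithium acetylide of 4 | [Li]C#CCOCc1ccc(OC)cc1 | intermediate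
6 | lithium alkoxide of 7 (both carbinol epimers) | CC(C)=CCC[C@@]1(C)O[C@H]1C(O[Li])C#CCOCc1ccc(OC)cc1 | intermediate
7 | 1-[(2S,3R)-3-methyl-3-(4-methylpent-3-en-1-yl)oxiran-2-yl]-4-[(4-methoxybenzyl)oxy]but-2-yn-1-ol, both C1 epimers | CC(C)=CCC[C@@]1(C)O[C@H]1C(O)C#CCOCc1ccc(OC)cc1 | intermediate
8 | 1-[(2R,3R)-3-methyl-3-(4-methylpent-3-en-1-yl)oxiran-2-yl]-4-[(4-methoxybenzyl)oxy]but-2-yn-1-one | CC(C)=CCC[C@@]1(C)O[C@H]1C(=O)C#CCOCc1ccc(OC)cc1 | intermediate
9 | (1R)-1-[(2S,3R)-3-methyl-3-(4-methylpent-3-en-1-yl)oxiran-2-yl]-4-[(4-methoxybenzyl)oxy]but-2-yn-1-ol | CC(C)=CCC[C@@]1(C)O[C@H]1[C@H](O)C#CCOCc1ccc(OC)cc1 | intermediate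
10 | (1R)-1-[(2S,3R)-3-methyl-3-(4-methylpent-3-en-1-yl)oxiran-2-yl]-4-[(4-methoxybenzyl)oxy]but-2-yn-1-yl methanesulfonate | CC(C)=CCC[C@@]1(C)O[C@H]1[C@H](OS(C)(=O)=O)C#CCOCc1ccc(OC)cc1 | intermediate
11 | (Ra)-2-{[(4-methoxybenzyl)oxy]methyl}-4-[(2S,3R)-3-methyl-3-(4-methylpent-3-en-1-yl)oxiran-2-yl]buta-2,3-dienoic acid | CC(C)=CCC[C@@]1(C)O[C@H]1C([H])=[C@]=C(COCc1ccc(OC)cc1)C(O)=O | intermediate
12 | (5R)-4-iodo-3-{[(4-methoxybenzyl)oxy]methyl}-5-[(2S,3R)-3-methyl-3-(4-methylpent-3-en-1-yl)oxiran-2-yl]furan-2(5H)-one (same spatial arrangement at C6 as the target; the descriptor is R only because iodine raises the priority of C4) | CC(C)=CCC[C@@]1(C)O[C@H]1[C@H]1OC(=O)C(COCc2ccc(OC)cc2)=C1I | intermediate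
13 | (2S)-4-{[(4-methoxybenzyl)oxy]methyl}-2-[(2S,3R)-3-methyl-3-(4-methylpent-3-en-1-yl)oxiran-2-yl]-5-oxo-2,5-dihydrofuran-3-carbaldehyde | CC(C)=CCC[C@@]1(C)O[C@H]1[C@H]1OC(=O)C(COCc2ccc(OC)cc2)=C1C=O | intermediate
14 | 4,4,5,5-tetramethyl-2-(propa-1,2-dien-1-yl)-1,3,2-dioxaborolane (allenylboronic acid pinacol ester) | C=C=CB1OC(C)(C)C(C)(C)O1 | starting material
15 | O-(pinacolatoboryl) derivative of 16 | CC(C)=CCC[C@@]1(C)O[C@H]1[C@H]1OC(=O)C(COCc2ccc(OC)cc2)=C1[C@@H](OB2OC(C)(C)C(C)(C)O2)CC#C | intermediate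
16 | (5S)-4-[(1S)-1-hydroxybut-3-yn-1-yl]-3-{[(4-methoxybenzyl)oxy]methyl}-5-[(2S,3R)-3-methyl-3-(4-methylpent-3-en-1-yl)oxiran-2-yl]furan-2(5H)-one | CC(C)=CCC[C@@]1(C)O[C@H]1[C@H]1OC(=O)C(COCc2ccc(OC)cc2)=C1[C@@H](O)CC#C | intermediate
17 | (1S)-1-{(2S)-4-{[(4-methoxybenzyl)oxy]methyl}-2-[(2S,3R)-3-methyl-3-(4-methylpent-3-en-1-yl)oxiran-2-yl]-5-oxo-2,5-dihydrofuran-3-yl}but-3-yn-1-yl propanoate | CC(C)=CCC[C@@]1(C)O[C@H]1[C@H]1OC(=O)C(COCc2ccc(OC)cc2)=C1[C@@H](OC(=O)CC)CC#C | intermediate
18 | (1S)-1-{(2S)-2-[(2S,3R)-3-(3,4-dihydroxy-4-methylpentyl)-3-methyloxiran-2-yl]-4-{[(4-methoxybenzyl)oxy]methyl}-5-oxo-2,5-dihydrofuran-3-yl}but-3-yn-1-yl propanoate (both diol epimers) | CC(C)(O)C(O)CC[C@@]1(C)O[C@H]1[C@H]1OC(=O)C(COCc2ccc(OC)cc2)=C1[C@@H](OC(=O)CC)CC#C | intermediate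
19 | (1S)-1-{(2S)-4-{[(4-methoxybenzyl)oxy]methyl}-2-[(2S,3R)-3-methyl-3-(3-oxopropyl)oxiran-2-yl]-5-oxo-2,5-dihydrofuran-3-yl}but-3-yn-1-yl propanoate | O=CCC[C@@]1(C)O[C@H]1[C@H]1OC(=O)C(COCc2ccc(OC)cc2)=C1[C@@H](OC(=O)CC)CC#C | intermediate
20 | (1S)-3-(acetyloxy)-1-{(2S)-4-{[(4-methoxybenzyl)oxy]methyl}-2-[(2S,3R)-3-methyl-3-(3-oxopropyl)oxiran-2-yl]-5-oxo-2,5-dihydrofuran-3-yl}but-3-en-1-yl propanoate | O=CCC[C@@]1(C)O[C@H]1[C@H]1OC(=O)C(COCc2ccc(OC)cc2)=C1[C@@H](OC(=O)CC)CC(=C)OC(C)=O | intermediate
21 | (4R,5S,6S,8S,10R)-10-acetoxy-4,5-epoxy-13-[(4-methoxybenzyl)oxy]-1-oxo-8-(propanoyloxy)germacr-7(11)-en-12,6-olide | CCC(=O)O[C@H]1C[C@@](C)(OC(C)=O)C(=O)CC[C@@]2(C)O[C@H]2[C@H]2OC(=O)C(COCc3ccc(OC)cc3)=C12 | intermediate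
22 | (4R,5S,6S,8S,10R)-10-acetoxy-4,5-epoxy-13-hydroxy-1-oxo-8-(propanoyloxy)germacr-7(11)-en-12,6-olide | CCC(=O)O[C@H]1C[C@@](C)(OC(C)=O)C(=O)CC[C@@]2(C)O[C@H]2[C@H]2OC(=O)C(CO)=C12 | intermediate
23 | CNP0285168.2, (4R,5S,6S,8S,10R)-10,13-diacetoxy-4,5-epoxy-1-oxo-8-(propanoyloxy)germacr-7(11)-en-12,6-olide | CCC(=O)O[C@H]1C[C@@](C)(OC(C)=O)C(=O)CC[C@@]2(C)O[C@H]2[C@H]2OC(=O)C(COC(C)=O)=C12 | target

**Step count and risks**
Total step count: 16. Longest linear sequence: 16 steps (from nerol 1).

Steps most likely to fail: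

1. Step 14 (the proposed carbene-catalysed macrocyclic hydroacylation). The risks are the entropic cost of the ten-membered ring, carbene-mediated acetyl transfer from the enol ester, base sensitivity of C6–H next to the oxirane, and unproven facial selectivity at C10. The fallback uses known chemistry and sets out from 19. Gold-catalysed hydration of the terminal alkyne (Ph3PAuCl/AgOTf, aqueous dioxane) gives the methyl ketone aldehyde F4. Samarium diiodide pinacol macrocyclisation of F4 (SmI2, THF, −78 °C, high dilution) gives the 1,10-diol F5, with C10 epimers separated. Oxidation of the secondary C1 hydroxyl (SO3·pyridine, DMSO, i-Pr2NEt) gives the tertiary α-ketol F6. Acetylation of F6 (Ac2O, DMAP, Et3N, 40 °C) returns to the route at 21.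

2. Step 7 (hydroxycarbonylation). Zerovalent palladium may ionise the allenyl oxirane of the product, or the oxirane may open. The fallback sets out from mesylate 10 and avoids palladium. Anti SN2' displacement with LiCuBr2 in THF gives the (Ra)-bromoallene F1. Bromine–lithium exchange (t-BuLi, Et2O, −100 °C) gives the configurationally stable allenyllithium F2. Carboxylation of F2 with CO2 and mild acidic work-up returns to the route at 11.

3. Step 10 (asymmetric propargylation of the hindered, sensitive aldehyde). Selectivity or conversion may be poor. The fallback sets out from 13 and replaces catalyst control by a non-selective addition followed by stereoinversion. Zinc-mediated Barbier propargylation (propargyl bromide, Zn, THF/aq. NH4Cl) gives 16 together with its C8 epimer, the (8R)-alcohol F3. After separation, 16 continues through step 11, and F3 is esterified with inversion by a Mitsunobu reaction (propanoic acid, PPh3, DIAD, toluene, 0 °C). Both streams return to the route at 17.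

**Further compounds**
F1 | step 7 | 1-({[(Ra)-2-bromo-4-[(2S,3R)-3-methyl-3-(4-methylpent-3-en-1-yl)oxiran-2-yl]buta-2,3-dien-1-yl]oxy}methyl)-4-methoxybenzene | CC(C)=CCC[C@@]1(C)O[C@H]1C([H])=[C@]=C(COCc1ccc(OC)cc1)Br
F2 | step 7 | allenyllithium from F1 (lithium in place of bromine, axis retained) | CC(C)=CCC[C@@]1(C)O[C@H]1C([H])=[C@]=C(COCc1ccc(OC)cc1)[Li]
F3 | step 10 | (5S)-4-[(1R)-1-hydroxybut-3-yn-1-yl]-3-{[(4-methoxybenzyl)oxy]methyl}-5-[(2S,3R)-3-methyl-3-(4-methylpent-3-en-1-yl)oxiran-2-yl]furan-2(5H)-one | CC(C)=CCC[C@@]1(C)O[C@H]1[C@H]1OC(=O)C(COCc2ccc(OC)cc2)=C1[C@H](O)CC#C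
F4 | step 14 | (1S)-1-{(2S)-4-{[(4-methoxybenzyl)oxy]methyl}-2-[(2S,3R)-3-methyl-3-(3-oxopropyl)oxiran-2-yl]-5-oxo-2,5-dihydrofuran-3-yl}-3-oxobutyl propanoate | O=CCC[C@@]1(C)O[C@H]1[C@H]1OC(=O)C(COCc2ccc(OC)cc2)=C1[C@@H](OC(=O)CC)CC(C)=O
F5 | step 14 | (4R,5S,6S,8S,10R)-4,5-epoxy-1,10-dihydroxy-13-[(4-methoxybenzyl)oxy]-8-(propanoyloxy)germacr-7(11)-en-12,6-olide (C1 epimers) | CCC(=O)O[C@H]1C[C@@](C)(O)C(O)CC[C@@]2(C)O[C@H]2[C@H]2OC(=O)C(COCc3ccc(OC)cc3)=C12
F6 | step 14 | (4R,5S,6S,8S,10R)-4,5-epoxy-10-hydroxy-13-[(4-methoxybenzyl)oxy]-1-oxo-8-(propanoyloxy)germacr-7(11)-en-12,6-olide | CCC(=O)O[C@H]1C[C@@](C)(O)C(=O)CC[C@@]2(C)O[C@H]2[C@H]2OC(=O)C(COCc3ccc(OC)cc3)=C12
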